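Assumption: boronic acid 3 is treated as a catalogue compound, and because the target has no stereocentre, the only stereogenic atoms in the route (in transient 13 and 15) are racemic and are erased before isolation.

## Structural features

The target is an isoflavone: a chromen-4-one (benzene ring A fused to 4-pyranone ring C) joined by a single C3–C1' bond to aryl ring B. It has no stereocentre, so no configuration has to be set and no stereocentres adjoin. Ring B is a syringyl unit (4'-OH between 3'- and 5'-OMe), an electron-rich phenol that is easily oxidised. Ring A is pentasubstituted: C5 bears OMe peri to the C4 carbonyl, C6 a methyl group, C7 a free OH, and only C8 carries hydrogen. The fragile elements are ring C (a vinylogous ester opened by hydroxide or amines at C2 and photoactive under short-wave UV), the 5-OMe group (cleaved by Lewis acids that chelate to C4=O) and the free phenols. The real difficulty is the O–C–O triad of ring A: the methyl must sit at C6 rather than C8, and the hindered peri 5-oxygen must be methylated while the more acidic, more accessible 7-oxygen stays free, which is the reverse of the innate reactivity of a 5,7-dihydroxychromone. The key step uses the C4a–C8a double bond of a preformed ring C as the vinyl unit of a vinylketene; C5, C6 and C7 then map onto a ketene carbonyl carbon and the methyl-bearing and oxygen-bearing carbons of a 1-siloxypropyne, so O5 arrives as a phenol and O7 as a silyl ether. Atom mapping of that step requires the diazoacetyl group on the pyranone carbon next to the ring oxygen (future C8a) and the aryl group on pyranone C5 (future C3); the structures of 7 and 16 used below meet this and need no correction.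

## Logic of the disconnections

19 ⇒ 18. The O–CH2 bond of a benzyl ether on the 4'-oxygen is cut. The syringyl phenol has to stay masked through oxidation, acyl activation, photolysis and O-methylation, and benzyl arrives ready-made in 3. The forward step must remove it under neutral conditions (hydrogenolysis), because Lewis acids would also take the 5-OMe group, and it must not reduce C2=C3.

18 ⇒ 17. The O–Si bond at O7 is cut. The silyl group is the one the benzannulation installs, so it costs no step and protects O7 while O5 is methylated. The forward cleavage needs buffered fluoride so that ring C is not opened.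

17 ⇒ 16. The O–CH3 bond at O5 is cut. In 16 the two ring A oxygens differ in kind (free chelated phenol at C5, silyl ether at C7), so methylation can only go to O5. The demand is alkylation of a hydrogen-bonded, flanked phenol without loosening the silyl ether.

16 ⇒ 7 + 11. C5–C6, C7–C8 and C4a–C5 are cut, which removes ring A altogether. The pentasubstituted benzene collapses to a two-carbon diazoacetyl side chain on a simple pyranone and a three-carbon ynol ether, and the position of the methyl between the oxygens is fixed by the alkyne. The forward step must generate the ketene from 7 without exciting the pyranone, and the ketene–alkyne union must be head-to-tail.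

7 ⇒ 5 (through 6). The bond between the side-chain carbonyl carbon and the diazo carbon is cut, i.e. acylation of a diazomethane equivalent. The acid must be activated without engaging the pyranone carbonyl, and the diazoalkane must acylate faster than it adds to the enone. (Trimethylsilyl)diazomethane is planned in place of diazomethane for handling reasons.

5 ⇒ 4. Only the oxidation level of the C2 substituent changes. The hydroxymethyl group is the one 1 already carries, so no carbon has to be introduced. The oxidant must leave the electron-rich ring B and the benzyl ether alone.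

4 ⇒ 2 + 3. The bond from pyranone C5 to C1' of ring B (the future C3–C1' bond) is cut by a cross-coupling disconnection. This detaches ring B as a purchasable boronic acid and leaves a pyranone triflate. The triflate must couple faster than it is hydrolysed by the base.

2 ⇒ 1. The O–S bond is cut. The forward step needs sulfonylation of the enolic 5-OH in the presence of the unprotected primary alcohol, which avoids a protection and deprotection pair.

11 ⇒ 8. The O–Si bond and the alkyne bond to the carbon that comes from dibromomethane are cut (ester to ynolate homologation). The three-carbon partner reduces to a bulk ester and a one-carbon unit, and the ynolate must be silylated on oxygen, which calls for a bulky silyl chloride.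

## Other disconnections considered

Alternative 1: The cut runs through C4a–C5 and C8–C8a, with ring C closed afterwards. Forward, the ketene acetal diene A2 would add to bromoalkynone A1, its CH2 terminus bonding to the bromine-bearing carbon and its acetal carbon to the acyl-bearing carbon. Loss of methanol and of the silyl group would give deoxybenzoin A3. Ring C would then need a one-carbon condensation at the benzylic CH2 (DMF dimethyl acetal) and a copper-mediated (CuI) closure of O1–C8a onto the aryl bromide, converging on 18.
- In favour: the diene and dienophile polarities are matched, so regiocontrol is the equal of the chosen plan. The 5-OMe group is in place from the outset with O7 free, which is better than the chosen plan because no chelated phenol has to be methylated late. No diazo compound or photochemistry is needed.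
- Against: A1 has an acidic CH2 between the ketone and an electron-rich arene and is prone to enolisation and alkyne–allene isomerisation in the presence of a basic, strongly nucleophilic ketene acetal. The fully substituted acetal terminus of A2 must bond next to the acyl group, a congested and probably stepwise event. A2 is hydrolytically labile.
- Comparison: this key step forms two ring bonds and leaves ring C to be made in two more operations, whereas the chosen step forms three bonds on a finished ring C. The overall step count would be about the same or slightly longer, with less robust partners.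

Alternative 2: The cut is at O1–C8a and C4–C4a, so ring C is formed last from a ring A aryne and a ring B three-carbon unit. Forward, CsF would release the aryne from ortho-silylaryl triflate A4. The enolate oxygen of formyl arylacetate A5 would add at C8a, and the aryl anion at C4a would acylate on the ester to give A6.
- In favour: this is the most convergent plan. A6 is one hydrogenolysis away from 19, which is better than the chosen plan's three steps after the key step. The expected aryne regiochemistry (nucleophile distal to the methoxy group, anion next to it) agrees with what is needed. It avoids diazo compounds and light.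
- Against: the enolate of A5 is ambident, and 1,3-dicarbonyl enolates normally attack arynes through carbon, which would lead to insertion products instead of the chromone. Protonation of the aryl anion before it acylates would stop at an aryl enol ether. A4 is a pentasubstituted benzene whose synthesis must itself differentiate two oxygens flanking a methyl group, so the central problem is moved earlier, not solved.
- Comparison: it is ahead on endgame economy. It is behind on total step count once A4 is made, and behind on the chemoselectivity of the key step, where the chosen plan relies on a single well-polarised bond-forming sequence.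

Alternative 3: The cut is at C7–C8 only. Forward, LiN(SiMe3)2 would remove a proton from the pyranone C2-methyl group of A7 (future C8), and the vinylogous enolate would attack the neighbouring ester carbon in a 6-exo-trig Claisen closure; tautomerisation would give A8, which is the same compound as 18.
- In favour: the ring closure has no regiochemical ambiguity, at least the equal of the chosen plan. O5 (from an enol methyl ether) and O7 (from the ester carbonyl) are differentiated by construction. A8 stands two steps further along than 16, which is better than the chosen plan after the key step. The reagents are benign.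
- Against: A7 is a tetrasubstituted pyranone carrying a fully substituted β-methoxyacrylate whose ester must lie cis to the pyranone. Its assembly (C-acylation at a hindered pyranone carbon, O-methylation with geometric control) would take more steps than it saves. In the key step the amide base can also attack or deprotonate C6 of the pyranone, or add to the vinylogous carbonate.
- Comparison: this key step makes one C–C bond where the chosen step makes three, so most of the complexity sits in the precursor. Overall step economy is expected to be worse despite the shorter endgame.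

Key step: step 6

## Route

Step 1
Reactants: 1 kojic acid [5-hydroxy-2-(hydroxymethyl)-4H-pyran-4-one]
Product: 2 6-(hydroxymethyl)-4-oxo-4H-pyran-3-yl trifluoromethanesulfonate
Conditions: PhNTf2, Et3N, DMF, 0 °C → rt
Reagents that add atoms: N-phenylbis(trifluoromethanesulfonimide), O=S(=O)(N(c1ccccc1)S(=O)(=O)C(F)(F)F)C(F)(F)F
Why: The enolic 5-OH is a vinylogous acid and is deprotonated by Et3N, and the mild triflyl donor PhNTf2 sulfonylates such oxyanions while leaving aliphatic alcohols alone (chemoselective phenol-type triflation).

Step 2
Reactants: 2 6-(hydroxymethyl)-4-oxo-4H-pyran-3-yl trifluoromethanesulfonate; 3 [4-(benzyloxy)-3,5-dimethoxyphenyl]boronic acid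
Product: 4 5-[4-(benzyloxy)-3,5-dimethoxyphenyl]-2-(hydroxymethyl)-4H-pyran-4-one
Conditions: Pd(PPh3)4 (cat.), K3PO4, 1,4-dioxane/H2O (10:1), 70 °C
Reagents that add atoms: none
Why: Suzuki–Miyaura coupling; the triflate on the electron-poor pyranone should add oxidatively to zerovalent palladium with ease, the electron-rich boronic acid transmetalates readily, and the free hydroxymethyl group is tolerated.

Step 3
Reactants: 4 5-[4-(benzyloxy)-3,5-dimethoxyphenyl]-2-(hydroxymethyl)-4H-pyran-4-one
Product: 5 5-[4-(benzyloxy)-3,5-dimethoxyphenyl]-4-oxo-4H-pyran-2-carboxylic acid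
Conditions: TEMPO (cat.), NaClO2, NaOCl (cat.), MeCN/NaH2PO4–Na2HPO4 buffer (pH 6.7), 35 °C
Reagents that add atoms: sodium chlorite, [Na+].[O-]Cl=O
Why: Anelli-type TEMPO oxidation with chlorite as terminal oxidant: the oxoammonium ion takes the alcohol to the aldehyde and NaClO2 takes it on to the acid near neutral pH. Only catalytic hypochlorite is present, which should spare ring B from chlorination, and the benzyl ether and pyranone are inert.

Step 4
Reactants: 5 5-[4-(benzyloxy)-3,5-dimethoxyphenyl]-4-oxo-4H-pyran-2-carboxylic acid
Product: 7 1-{5-[4-(benzyloxy)-3,5-dimethoxyphenyl]-4-oxo-4H-pyran-2-yl}-2-diazoethan-1-one, via acid chloride 6 (not isolated)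
Conditions: (COCl)2, DMF (cat.), CH2Cl2, 0 °C → rt; evaporate; then Me3SiCHN2 (2 equiv), MeCN/THF, 0 °C → rt
Reagents that add atoms: oxalyl chloride, O=C(Cl)C(=O)Cl (chlorine of 6 only); (trimethylsilyl)diazomethane, C[Si](C)(C)C=[N+]=[N-] (the CHN2 unit of 7)
Why: Acid chloride formation through the chloroiminium catalyst, then C-acylation of the diazoalkane with loss of the silyl group as Me3SiCl (Arndt–Eistert-type diazo ketone synthesis). The acid chloride has no α-hydrogen, so no ketene pathway competes, and the non-explosive silyl reagent replaces diazomethane.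

Step 5
Reactants: 8 ethyl acetate
Product: 11 triisopropyl(prop-1-yn-1-yloxy)silane, via lithium dibromoenolate 9 (not isolated), via lithium ynolate 10 (not isolated)
Conditions: CH2Br2, lithium 2,2,6,6-tetramethylpiperidide, THF, −78 °C; LiN(SiMe3)2; then n-BuLi, −78 °C → rt; then i-Pr3SiCl, −78 °C → rt
Reagents that add atoms: dibromomethane, BrCBr (the methyl-bearing alkyne carbon of 11; carbon and bromine of 9); chlorotriisopropylsilane, CC(C)[Si](Cl)(C(C)C)C(C)C; lithium bis(trimethylsilyl)amide, [Li+].C[Si](C)(C)[N-][Si](C)(C)C and n-butyllithium, [Li]CCCC (lithium of 9 and 10)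
Why: Kowalski ester homologation stopped at the ynolate: LiCHBr2 adds to the ester at −78 °C faster than it enolises it, the adduct collapses to 9, and bromine–lithium exchange triggers a 1,2-shift of the methyl group to give 10. The bulky silyl chloride then silylates oxygen and not carbon.

Step 6
Reactants: 7 1-{5-[4-(benzyloxy)-3,5-dimethoxyphenyl]-4-oxo-4H-pyran-2-yl}-2-diazoethan-1-one; 11 triisopropyl(prop-1-yn-1-yloxy)silane
Product: 16 3-[4-(benzyloxy)-3,5-dimethoxyphenyl]-5-hydroxy-6-methyl-7-[(triisopropylsilyl)oxy]-4H-chromen-4-one, via pyranonylketene 12 (not isolated), via vinylcyclobutenone 13 (not isolated), via dienylketene 14 (not isolated), via 4aH-chromene-4,5-dione 15 (not isolated)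
Conditions: 11 (1.5 equiv), hν (365 nm), degassed ClCH2CH2Cl, rt; then 80 °C
Reagents that add atoms: none
Why: Excitation of the diazo ketone at 365 nm expels N2 and the pyranonyl carbon migrates to the carbene centre (Wolff rearrangement), giving ketene 12. The electron-rich ynol ether 11 adds to 12 in a polar (2+2) cycloaddition in which its methyl-bearing carbon, the nucleophilic end β to oxygen, bonds to the ketene carbonyl carbon (C5–C6) and its siloxy carbon bonds to the ketene CH (C7–C8), giving cyclobutenone 13. On warming, 13 opens by reversible 4π conrotatory cleavage of the C5–C8 bond to dienylketene 14, and the isomer with the pyranone turned outward can only re-close, so the material drains through 14. Ring A then closes by thermal 6π disrotatory electrocyclisation, the ketene carbon bonding to pyranone C3 (C4a–C5), the only carbon terminus available because the other neighbour of the side chain is the ring oxygen; the weakly aromatic 4-pyranone loses little stabilisation, so its C2=C3 bond behaves as an ordinary vinyl group. Dione 15 enolises at once to phenol 16, driven by aromatisation and the hydrogen bond to the C4 carbonyl. The closest known reaction type is the second-generation Danheiser benzannulation of unsaturated and heteroaryl diazomethyl ketones with siloxyalkynes. No stereocentre is created in 16, those of 13 and 15 being transient and racemic. The step needs regioselectivity in the (2+2) event, secured by the oxygen polarisation of 11, and selective excitation of the diazo ketone, secured by irradiating beyond the π–π* band of the pyranone; the chelated 5-OH of 16 is a poor nucleophile, which should limit ester formation with 12.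

Step 7
Reactants: 16 3-[4-(benzyloxy)-3,5-dimethoxyphenyl]-5-hydroxy-6-methyl-7-[(triisopropylsilyl)oxy]-4H-chromen-4-one
Product: 17 3-[4-(benzyloxy)-3,5-dimethoxyphenyl]-5-methoxy-6-methyl-7-[(triisopropylsilyl)oxy]-4H-chromen-4-one
Conditions: MeI (excess), Ag2O, DMF, rt, dark
Reagents that add atoms: iodomethane, CI
Why: Purdie–Kuhn methylation: Ag2O acts as a mild base and iodide acceptor, so the chelated 5-OH, the only free hydroxyl in 16, should be alkylated under essentially neutral conditions that leave the aryl silyl ether at O7 in place. If the step is slow the failure is recoverable, whereas silyl loss under carbonate bases would methylate O7 irreversibly.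

Step 8
Reactants: 17 3-[4-(benzyloxy)-3,5-dimethoxyphenyl]-5-methoxy-6-methyl-7-[(triisopropylsilyl)oxy]-4H-chromen-4-one
Product: 18 3-[4-(benzyloxy)-3,5-dimethoxyphenyl]-7-hydroxy-5-methoxy-6-methyl-4H-chromen-4-one
Conditions: n-Bu4NF, AcOH, THF, 0 °C → rt
Reagents that add atoms: none
Why: Fluoride-driven Si–O cleavage of the aryl silyl ether; acetic acid buffers the liberated phenoxide so that the base-sensitive ring C is not opened, and the methyl and benzyl ethers are inert.

Step 9
Reactants: 18 3-[4-(benzyloxy)-3,5-dimethoxyphenyl]-7-hydroxy-5-methoxy-6-methyl-4H-chromen-4-one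
Product: 19 7-hydroxy-3-(4-hydroxy-3,5-dimethoxyphenyl)-5-methoxy-6-methyl-4H-chromen-4-one
Conditions: H2 (1 atm), Pd/C (10 %), EtOAc/MeOH, rt
Reagents that add atoms: none
Why: Hydrogenolysis of the benzyl aryl ether; the chromone C2=C3 bond belongs to a vinylogous ester and should be reduced far more slowly, and the absence of Lewis acid keeps the 5-OMe group intact.

## Compound list

1 | kojic acid, 5-hydroxy-2-(hydroxymethyl)-4H-pyran-4-one | OCc1cc(=O)c(O)co1 | starting material
2 | 6-(hydroxymethyl)-4-oxo-4H-pyran-3-yl trifluoromethanesulfonate | OCc1cc(=O)c(OS(=O)(=O)C(F)(F)F)co1 | intermediate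
3 | [4-(benzyloxy)-3,5-dimethoxyphenyl]boronic acid | COc1cc(B(O)O)cc(OC)c1OCc1ccccc1 | starting material
4 | 5-[4-(benzyloxy)-3,5-dimethoxyphenyl]-2-(hydroxymethyl)-4H-pyran-4-one | OCc1cc(=O)c(-c2cc(OC)c(OCc3ccccc3)c(OC)c2)co1 | intermediate
5 | 5-[4-(benzyloxy)-3,5-dimethoxyphenyl]-4-oxo-4H-pyran-2-carboxylic acid | OC(=O)c1cc(=O)c(-c2cc(OC)c(OCc3ccccc3)c(OC)c2)co1 | intermediate
6 | 5-[4-(benzyloxy)-3,5-dimethoxyphenyl]-4-oxo-4H-pyran-2-carbonyl chloride | ClC(=O)c1cc(=O)c(-c2cc(OC)c(OCc3ccccc3)c(OC)c2)co1 | intermediate (not isolated)
7 | 1-{5-[4-(benzyloxy)-3,5-dimethoxyphenyl]-4-oxo-4H-pyran-2-yl}-2-diazoethan-1-one | [N-]=[N+]=CC(=O)c1cc(=O)c(-c2cc(OC)c(OCc3ccccc3)c(OC)c2)co1 | intermediate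
8 | ethyl acetate | CCOC(C)=O | starting material
9 | lithium 1,1-dibromoprop-1-en-2-olate | [Li+].CC([O-])=C(Br)Br | intermediate (not isolated)
10 | lithium prop-1-yn-1-olate | [Li+].CC#C[O-] | intermediate (not isolated)
11 | triisopropyl(prop-1-yn-1-yloxy)silane | CC#CO[Si](C(C)C)(C(C)C)C(C)C | intermediate
12 | 2-{5-[4-(benzyloxy)-3,5-dimethoxyphenyl]-4-oxo-4H-pyran-2-yl}ethen-1-one | O=C=Cc1cc(=O)c(-c2cc(OC)c(OCc3ccccc3)c(OC)c2)co1 | intermediate (not isolated)
13 | 4-{5-[4-(benzyloxy)-3,5-dimethoxyphenyl]-4-oxo-4H-pyran-2-yl}-2-methyl-3-[(triisopropylsilyl)oxy]cyclobut-2-en-1-one (racemic) | CC1=C(O[Si](C(C)C)(C(C)C)C(C)C)C(c2cc(=O)c(-c3cc(OC)c(OCc4ccccc4)c(OC)c3)co2)C1=O | intermediate (not isolated)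
14 | (3E)-4-{5-[4-(benzyloxy)-3,5-dimethoxyphenyl]-4-oxo-4H-pyran-2-yl}-2-methyl-3-[(triisopropylsilyl)oxy]buta-1,3-dien-1-one | O=C=C(C)/C(O[Si](C(C)C)(C(C)C)C(C)C)=C\c1cc(=O)c(-c2cc(OC)c(OCc3ccccc3)c(OC)c2)co1 | intermediate (not isolated)
15 | 3-[4-(benzyloxy)-3,5-dimethoxyphenyl]-6-methyl-7-[(triisopropylsilyl)oxy]-4aH-chromene-4,5-dione (racemic) | CC1=C(O[Si](C(C)C)(C(C)C)C(C)C)C=C2OC=C(c3cc(OC)c(OCc4ccccc4)c(OC)c3)C(=O)C2C1=O | intermediate (not isolated)
16 | 3-[4-(benzyloxy)-3,5-dimethoxyphenyl]-5-hydroxy-6-methyl-7-[(triisopropylsilyl)oxy]-4H-chromen-4-one | COc1cc(-c2coc3cc(O[Si](C(C)C)(C(C)C)C(C)C)c(C)c(O)c3c2=O)cc(OC)c1OCc1ccccc1 | intermediate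
17 | 3-[4-(benzyloxy)-3,5-dimethoxyphenyl]-5-methoxy-6-methyl-7-[(triisopropylsilyl)oxy]-4H-chromen-4-one | COc1cc(-c2coc3cc(O[Si](C(C)C)(C(C)C)C(C)C)c(C)c(OC)c3c2=O)cc(OC)c1OCc1ccccc1 | intermediate
18 | 3-[4-(benzyloxy)-3,5-dimethoxyphenyl]-7-hydroxy-5-methoxy-6-methyl-4H-chromen-4-one | COc1cc(-c2coc3cc(O)c(C)c(OC)c3c2=O)cc(OC)c1OCc1ccccc1 | intermediate
19 | 7-hydroxy-3-(4-hydroxy-3,5-dimethoxyphenyl)-5-methoxy-6-methyl-4H-chromen-4-one | COc1cc(-c2coc3cc(O)c(C)c(OC)c3c2=O)cc(OC)c1O | target

## Step count and least certain steps

Total: 9 steps. Longest linear sequence: 8 steps (steps 1 to 4 and 6 to 9, from 1); the ynol ether branch is one step (step 5).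

Step 6 (key step). Light could also excite the 4-pyranone chromophore and trigger its photoisomerisation, and the accumulating chromone could screen the diazo ketone and stall the Wolff step. Ketene 12 could be lost to hydration, dimerisation or acylation of the phenolic product, and the thermal conversion of 13 could stop short. The fallback removes light from the ketene-forming event, sets out from 7 and comes back to the route at 16:
- A silver-promoted Wolff rearrangement in aqueous THF (PhCO2Ag, Et3N) should give {5-[4-(benzyloxy)-3,5-dimethoxyphenyl]-4-oxo-4H-pyran-2-yl}acetic acid F1.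
- (COCl)2 with catalytic DMF should convert it to {5-[4-(benzyloxy)-3,5-dimethoxyphenyl]-4-oxo-4H-pyran-2-yl}acetyl chloride F2.
- Slow addition of Et3N to F2 in the presence of 11 should generate 12 by dehydrochlorination and give 13 thermally; heating at 80 °C then leads through 14 and 15 to 16.

Step 4. The diazoalkane could add as a 1,3-dipole across the electron-poor pyranone double bonds instead of being acylated. Oxalyl chloride or the chloroiminium catalyst could activate the pyranone carbonyl oxygen, and HCl could capture the diazo ketone as a chloromethyl ketone. The fallback avoids any free diazoalkane, sets out from 6 and comes back at 7: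
- Palladium-catalysed acylation of MeZnCl (Pd(PPh3)4, THF, 0 °C; Negishi ketone synthesis) should give 2-acetyl-5-[4-(benzyloxy)-3,5-dimethoxyphenyl]-4H-pyran-4-one F3.
- Kinetic enolisation with LiN(SiMe3)2 at −78 °C and trapping with CF3CO2CH2CF3 should give 1-{5-[4-(benzyloxy)-3,5-dimethoxyphenyl]-4-oxo-4H-pyran-2-yl}-4,4,4-trifluorobutane-1,3-dione F4, used crude.
- Detrifluoroacetylative diazo transfer (MsN3, Et3N, H2O, MeCN) should deliver 7.

Step 7. The hydrogen-bonded 5-OH, flanked by the C6 methyl group, may be alkylated only sluggishly. Forcing the reaction with stronger bases would invite silyl loss followed by methylation at O7. The fallback trades the silyl group for a second benzyl group before methylation, sets out from 16 and comes back at 19: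
- n-Bu4NF/AcOH should give 3-[4-(benzyloxy)-3,5-dimethoxyphenyl]-5,7-dihydroxy-6-methyl-4H-chromen-4-one F5.
- BnBr with K2CO3 in acetone should alkylate only the more acidic, non-chelated 7-OH to give 7-(benzyloxy)-3-[4-(benzyloxy)-3,5-dimethoxyphenyl]-5-hydroxy-6-methyl-4H-chromen-4-one F6.
- MeI with K2CO3 in warm DMF, now free of any silyl group, should give 7-(benzyloxy)-3-[4-(benzyloxy)-3,5-dimethoxyphenyl]-5-methoxy-6-methyl-4H-chromen-4-one F7.
- One hydrogenolysis (H2, Pd/C) should remove both benzyl groups and give 19.

Step 1. Sulfonylation could spread to the primary alcohol or go twice, and the unprotected hydroxymethyl group could later slow the coupling of step 2 or promote triflate hydrolysis. The fallback protects the alcohol first, sets out from 1 and comes back at 4: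
- t-BuMe2SiCl with imidazole in DMF should silylate the primary alcohol to give 2-({[tert-butyl(dimethyl)silyl]oxy}methyl)-5-hydroxy-4H-pyran-4-one F8.
- Tf2O with pyridine in CH2Cl2 should give 6-({[tert-butyl(dimethyl)silyl]oxy}methyl)-4-oxo-4H-pyran-3-yl trifluoromethanesulfonate F9.
- Suzuki–Miyaura coupling with 3 (Pd(PPh3)4, K3PO4) should give 5-[4-(benzyloxy)-3,5-dimethoxyphenyl]-2-({[tert-butyl(dimethyl)silyl]oxy}methyl)-4H-pyran-4-one F10.
- n-Bu4NF/AcOH should release 4.

Step 3. Hypochlorite formed in the catalytic cycle could chlorinate ring B, or the oxidation could stop at the aldehyde stage. The fallback separates the two oxidation levels, sets out from 4 and comes back at 5: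
- MnO2 in CH2Cl2 should oxidise the activated (allylic-type) alcohol to 5-[4-(benzyloxy)-3,5-dimethoxyphenyl]-4-oxo-4H-pyran-2-carbaldehyde F11.
- Pinnick oxidation (NaClO2, NaH2PO4, 2-methylbut-2-ene as chlorine scavenger, t-BuOH/H2O) should give 5.

## Further compounds

F1 | step 6 | {5-[4-(benzyloxy)-3,5-dimethoxyphenyl]-4-oxo-4H-pyran-2-yl}acetic acid | OC(=O)Cc1cc(=O)c(-c2cc(OC)c(OCc3ccccc3)c(OC)c2)co1
F2 | step 6 | {5-[4-(benzyloxy)-3,5-dimethoxyphenyl]-4-oxo-4H-pyran-2-yl}acetyl chloride | ClC(=O)Cc1cc(=O)c(-c2cc(OC)c(OCc3ccccc3)c(OC)c2)co1
F3 | step 4 | 2-acetyl-5-[4-(benzyloxy)-3,5-dimethoxyphenyl]-4H-pyran-4-one | CC(=O)c1cc(=O)c(-c2cc(OC)c(OCc3ccccc3)c(OC)c2)co1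
F4 | step 4 | 1-{5-[4-(benzyloxy)-3,5-dimethoxyphenyl]-4-oxo-4H-pyran-2-yl}-4,4,4-trifluorobutane-1,3-dione | O=C(CC(=O)C(F)(F)F)c1cc(=O)c(-c2cc(OC)c(OCc3ccccc3)c(OC)c2)co1
F5 | step 7 | 3-[4-(benzyloxy)-3,5-dimethoxyphenyl]-5,7-dihydroxy-6-methyl-4H-chromen-4-one | COc1cc(-c2coc3cc(O)c(C)c(O)c3c2=O)cc(OC)c1OCc1ccccc1
F6 | step 7 | 7-(benzyloxy)-3-[4-(benzyloxy)-3,5-dimethoxyphenyl]-5-hydroxy-6-methyl-4H-chromen-4-one | COc1cc(-c2coc3cc(OCc4ccccc4)c(C)c(O)c3c2=O)cc(OC)c1OCc1ccccc1
F7 | step 7 | 7-(benzyloxy)-3-[4-(benzyloxy)-3,5-dimethoxyphenyl]-5-methoxy-6-methyl-4H-chromen-4-one | COc1cc(-c2coc3cc(OCc4ccccc4)c(C)c(OC)c3c2=O)cc(OC)c1OCc1ccccc1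
F8 | step 1 | 2-({[tert-butyl(dimethyl)silyl]oxy}methyl)-5-hydroxy-4H-pyran-4-one | CC(C)(C)[Si](C)(C)OCc1cc(=O)c(O)co1
F9 | step 1 | 6-({[tert-butyl(dimethyl)silyl]oxy}methyl)-4-oxo-4H-pyran-3-yl trifluoromethanesulfonate | CC(C)(C)[Si](C)(C)OCc1cc(=O)c(OS(=O)(=O)C(F)(F)F)co1
F10 | step 1 | 5-[4-(benzyloxy)-3,5-dimethoxyphenyl]-2-({[tert-butyl(dimethyl)silyl]oxy}methyl)-4H-pyran-4-one | CC(C)(C)[Si](C)(C)OCc1cc(=O)c(-c2cc(OC)c(OCc3ccccc3)c(OC)c2)co1
F11 | step 3 | 5-[4-(benzyloxy)-3,5-dimethoxyphenyl]-4-oxo-4H-pyran-2-carbaldehyde | O=Cc1cc(=O)c(-c2cc(OC)c(OCc3ccccc3)c(OC)c2)co1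
A1 | alternative 1 | 1-[4-(benzyloxy)-3,5-dimethoxyphenyl]-4-bromobut-3-yn-2-one | BrC#CC(=O)Cc1cc(OC)c(OCc2ccccc2)c(OC)c1
A2 | alternative 1 | [(4,4-dimethoxy-3-methylbuta-1,3-dien-2-yl)oxy]trimethylsilane | COC(OC)=C(C)C(=C)O[Si](C)(C)C
A3 | alternative 1 | 2-[4-(benzyloxy)-3,5-dimethoxyphenyl]-1-(2-bromo-4-hydroxy-6-methoxy-5-methylphenyl)ethan-1-one | COc1c(C)c(O)cc(Br)c1C(=O)Cc1cc(OC)c(OCc2ccccc2)c(OC)c1
A4 | alternative 2 | 5-(benzyloxy)-3-methoxy-4-methyl-2-(trimethylsilyl)phenyl trifluoromethanesulfonate | COc1c(C)c(OCc2ccccc2)cc(OS(=O)(=O)C(F)(F)F)c1[Si](C)(C)C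
A5 | alternative 2 | methyl 2-[4-(benzyloxy)-3,5-dimethoxyphenyl]-3-oxopropanoate | COC(=O)C(C=O)c1cc(OC)c(OCc2ccccc2)c(OC)c1
A6 | alternative 2 | 7-(benzyloxy)-3-[4-(benzyloxy)-3,5-dimethoxyphenyl]-5-methoxy-6-methyl-4H-chromen-4-one | COc1cc(-c2coc3cc(OCc4ccccc4)c(C)c(OC)c3c2=O)cc(OC)c1OCc1ccccc1
A7 | alternative 3 | methyl (2E)-3-{5-[4-(benzyloxy)-3,5-dimethoxyphenyl]-2-methyl-4-oxo-4H-pyran-3-yl}-3-methoxy-2-methylprop-2-enoate | COC(=O)/C(C)=C(/OC)c1c(C)occ(-c2cc(OC)c(OCc3ccccc3)c(OC)c2)c1=O
A8 | alternative 3 | 3-[4-(benzyloxy)-3,5-dimethoxyphenyl]-7-hydroxy-5-methoxy-6-methyl-4H-chromen-4-one | COc1cc(-c2coc3cc(O)c(C)c(OC)c3c2=O)cc(OC)c1OCc1ccccc1
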